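## Retrosynthetic overview

1. Feature: in pyranone ring C (O1–C2–C3–C4–C4a–C8a), C4 is a single carbonyl carbon held between C4a of ring A and C3 of the C3=C2–aryl (ring B) unit. O1 sits on C8a, ortho to C4a. C4 is therefore CO, C3/C2 a terminal arylacetylene, and C4a/O1 an ortho-iodophenol.
2. Endgame: 24 ⇐ H2/Pd on 5,8-quinone 22 ⇐ ceric oxidation of the para-related 5-OMe/8-OMe pair of 21 (3-OMe and 7-OMe stay) ⇐ C3 lithiation–borylation–oxidation and O-methylation of flavone 17.
3. Key disconnection: 17 ⇐ iodophenol 9 + alkyne 13 + CO 14 (bonds C4a–C4, C4–C3, O1–C2). Rings A and B are bought as arenes, and ring C is the only ring built.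
4. 9 ⇐ carbamate-directed ortho-lithiation/iodination of 6 ⇐ aldehyde 1 (carbamoylation, Baeyer–Villiger, methylation). 13 ⇐ aldehyde 10 (benzylation, Ohira–Bestmann homologation).

Key step: step 8

Assumption: the target has no stereocentre, stereogenic axis or configurable double bond. It is achiral, so the single-enantiomer requirement needs no stereocontrol.

## Route

Step 1
Reactants: 1 3-hydroxy-4,5-dimethoxybenzaldehyde; 2 N,N-diethylcarbamoyl chloride
Product: 3 5-formyl-2,3-dimethoxyphenyl N,N-diethylcarbamate
Conditions: K2CO3, MeCN, reflux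
Reagents that add atoms: none
Why: O-carbamoylation of the phenoxide (nucleophilic acyl substitution) masks the future O1 hydroxyl for the peracid step and installs the strongest oxygen-based directing group for the later metalation, while the aldehyde is inert to carbonate.

Step 2
Reactants: 3 5-formyl-2,3-dimethoxyphenyl N,N-diethylcarbamate
Product: 5 5-hydroxy-2,3-dimethoxyphenyl N,N-diethylcarbamate, via aryl formate 4 (not isolated)
Conditions: mCPBA, CH2Cl2, 0 °C → rt; then K2CO3 (cat.), MeOH, rt
Reagents that add atoms: mCPBA, OOC(=O)c1cccc(Cl)c1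
Why: In this Baeyer–Villiger (Dakin-type) oxidation the aryl group, activated by its para-methoxy group, should migrate in preference to hydride, and the resulting formate is removed by mild transesterification that leaves the much less electrophilic diethylcarbamate untouched.

Step 3
Reactants: 5 5-hydroxy-2,3-dimethoxyphenyl N,N-diethylcarbamate
Product: 6 2,3,5-trimethoxyphenyl N,N-diethylcarbamate
Conditions: MeI, K2CO3, acetone, reflux
Reagents that add atoms: iodomethane, CI
Why: Williamson etherification of the only free phenol gives the future 5-OMe group, and the carbamate is stable to carbonate in acetone.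

Step 4
Reactants: 6 2,3,5-trimethoxyphenyl N,N-diethylcarbamate
Product: 8 2-iodo-3,5,6-trimethoxyphenyl N,N-diethylcarbamate, via aryllithium 7 (not isolated)
Conditions: s-BuLi, TMEDA, THF, −78 °C; then I2, THF, −78 °C → rt
Reagents that add atoms: iodine, II; sec-butyllithium, [Li]C(C)CC (lithium held only in 7)
Why: In this directed ortho-metalation the carbamate has only one free ortho position, which also lies next to a methoxy group, so complex-induced deprotonation there should outrun the site between two methoxy groups, and holding −78 °C suppresses the anionic ortho-Fries shift before iodine quenches the anion.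

Step 5
Reactants: 8 2-iodo-3,5,6-trimethoxyphenyl N,N-diethylcarbamate
Product: 9 2-iodo-3,5,6-trimethoxyphenol
Conditions: NaOH, EtOH–H2O, reflux, Ar; then dilute HCl
Reagents that add atoms: none
Why: Basic acyl–oxygen hydrolysis of the aryl carbamate frees the single phenol, and the unactivated aryl iodide and the methyl ethers are inert to hydroxide.

Step 6
Reactants: 10 3,4,5-trihydroxybenzaldehyde
Product: 11 3,4,5-tris(benzyloxy)benzaldehyde
Conditions: BnBr (3.6 equiv), K2CO3, DMF, 60 °C, N2
Reagents that add atoms: benzyl bromide, BrCc1ccccc1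
Why: Threefold Williamson benzylation under inert gas protects the oxidation-prone pyrogallol as ethers that survive base, organolithium amide, palladium/CO and cerium(IV) and fall off by hydrogenolysis at the end.

Step 7
Reactants: 11 3,4,5-tris(benzyloxy)benzaldehyde; 12 dimethyl (1-diazo-2-oxopropyl)phosphonate
Product: 13 5-ethynyl-1,2,3-tris(benzyloxy)benzene
Conditions: K2CO3, MeOH–THF, 0 °C → rt
Reagents that add atoms: none
Why: In this Seyferth–Gilbert homologation (Ohira–Bestmann variant) methanolysis unmasks the diazomethylphosphonate anion, which olefinates the non-enolisable aldehyde, and loss of N2 with a 1,2-hydrogen shift gives the terminal alkyne whose new carbon becomes C3.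

Step 8
Reactants: 9 2-iodo-3,5,6-trimethoxyphenol; 13 5-ethynyl-1,2,3-tris(benzyloxy)benzene; 14 carbon monoxide
Product: 17 3',4',5'-tris(benzyloxy)-5,7,8-trimethoxyflavone, via hydroxyaryl ynone 15 (not isolated), via diethylamino enone 16 (not isolated)
Conditions: PdCl2(dppf) (5 mol %), CO (20 bar), Et2NH–DMF, 120 °C, autoclave, no copper
Reagents that add atoms: diethylamine, CCNCC (held only in 16)
Why: Pd(0) inserts into the C–I bond at the future C4a, CO insertion gives the aroyl–palladium species (C4a–C4), and transfer of the amine-deprotonated alkyne followed by reductive elimination gives ynone 15 (C4–C3). The closest known reaction type is the copper-free carbonylative Sonogashira annulation of 2-iodophenols with terminal arylacetylenes to flavones. Diethylamine then adds to the β-carbon of 15 (future C2) to give enaminone 16, and the C8a hydroxyl displaces the amine by addition–elimination, so ring C closes by a formal 6-endo-dig O1–C2 bond formation. The step needs 6-endo over 5-exo closure (aurone), which the enaminone pathway secures by fixing the electrophilic site at C2, and carbonylative over direct coupling (2-arylbenzofuran), which CO pressure, the absence of copper and the fast CO insertion of an electron-rich aryl–palladium favour. The 5,7,8 rather than 5,6,7 oxygenation pattern is fixed by the substrate, because 9 carries only one free hydroxyl and it lies ortho to iodine. No stereocentre is formed.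

Step 9
Reactants: 17 3',4',5'-tris(benzyloxy)-5,7,8-trimethoxyflavone
Product: 20 3',4',5'-tris(benzyloxy)-3-hydroxy-5,7,8-trimethoxyflavone, via 3-lithioflavone 18 (not isolated), via 3-boronate 19 (not isolated)
Conditions: LDA, THF, −78 °C; B(OMe)3, −78 → 0 °C; AcOH, 30 % aq. H2O2, 0 °C → rt
Reagents that add atoms: hydrogen peroxide, OO (the C3 oxygen); trimethyl borate, COB(OC)OC (boron held only in 19); lithium diisopropylamide, [Li]N(C(C)C)C(C)C (lithium held only in 18)
Why: This is the carbonyl-assisted C3 lithiation of a flavone followed by borate trapping and boronate oxidation (1,2-shift from boron to oxygen), and LDA is too weak a base to metalate the aryl C–H or benzylic ether positions, so only the vinylic C3–H next to C4=O should react.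

Step 10
Reactants: 20 3',4',5'-tris(benzyloxy)-3-hydroxy-5,7,8-trimethoxyflavone
Product: 21 3',4',5'-tris(benzyloxy)-3,5,7,8-tetramethoxyflavone
Conditions: MeI, K2CO3, acetone, reflux
Reagents that add atoms: iodomethane, CI
Why: Williamson methylation of the only free hydroxyl, the acidic enolic 3-OH, installs the 3-methoxy group of the target.

Step 11
Reactants: 21 3',4',5'-tris(benzyloxy)-3,5,7,8-tetramethoxyflavone
Product: 22 3,7-dimethoxy-2-[3,4,5-tris(benzyloxy)phenyl]-4H-chromene-4,5,8-trione
Conditions: (NH4)2Ce(NO3)6 (2.2 equiv), MeCN–CH2Cl2–H2O, 0 °C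
Reagents that add atoms: water, O
Why: In this ceric ammonium nitrate oxidative demethylation of a 1,4-dimethoxyarene, electron transfer should occur from tetra-oxygenated ring A, the most easily oxidised part, water adds at C5 and C8 with loss of methanol to give the para-quinone, and the 7-OMe, the 3-OMe and the plain benzyl ethers have no para partner and should remain.

Step 12
Reactants: 22 3,7-dimethoxy-2-[3,4,5-tris(benzyloxy)phenyl]-4H-chromene-4,5,8-trione
Product: 24 5,8,3',4',5'-pentahydroxy-3,7-dimethoxyflavone, via tribenzyl hydroquinone 23 (not isolated)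
Conditions: H2 (1 atm), 10 % Pd/C, THF–MeOH, rt; filtration and concentration under Ar
Reagents that add atoms: none
Why: Catalytic hydrogenation first reduces the quinone to the aromatic 5,8-hydroquinone and then cleaves the three benzyl ethers by hydrogenolysis, the tetrasubstituted conjugated C2=C3 bond is inert at 1 atm, and the neutral medium avoids any Wessely–Moser isomerisation.

## Compound list

1 | 3-hydroxy-4,5-dimethoxybenzaldehyde | COc1cc(C=O)cc(O)c1OC | starting material
2 | N,N-diethylcarbamoyl chloride | CCN(CC)C(=O)Cl | starting material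
3 | 5-formyl-2,3-dimethoxyphenyl N,N-diethylcarbamate | COc1cc(C=O)cc(OC(=O)N(CC)CC)c1OC | intermediate
4 | 5-(formyloxy)-2,3-dimethoxyphenyl N,N-diethylcarbamate (not isolated) | COc1cc(OC=O)cc(OC(=O)N(CC)CC)c1OC | intermediate
5 | 5-hydroxy-2,3-dimethoxyphenyl N,N-diethylcarbamate | COc1cc(O)cc(OC(=O)N(CC)CC)c1OC | intermediate
6 | 2,3,5-trimethoxyphenyl N,N-diethylcarbamate | COc1cc(OC)cc(OC(=O)N(CC)CC)c1OC | intermediate
7 | 2-lithio-3,5,6-trimethoxyphenyl N,N-diethylcarbamate (not isolated) | COc1cc(OC)c([Li])c(OC(=O)N(CC)CC)c1OC | intermediate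
8 | 2-iodo-3,5,6-trimethoxyphenyl N,N-diethylcarbamate | COc1cc(OC)c(I)c(OC(=O)N(CC)CC)c1OC | intermediate
9 | 2-iodo-3,5,6-trimethoxyphenol | COc1cc(OC)c(I)c(O)c1OC | intermediate
10 | 3,4,5-trihydroxybenzaldehyde | O=Cc1cc(O)c(O)c(O)c1 | starting material
11 | 3,4,5-tris(benzyloxy)benzaldehyde | O=Cc1cc(OCc2ccccc2)c(OCc2ccccc2)c(OCc2ccccc2)c1 | intermediate
12 | dimethyl (1-diazo-2-oxopropyl)phosphonate | COP(=O)(OC)C(=[N+]=[N-])C(C)=O | starting material
13 | 5-ethynyl-1,2,3-tris(benzyloxy)benzene | C#Cc1cc(OCc2ccccc2)c(OCc2ccccc2)c(OCc2ccccc2)c1 | intermediate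
14 | carbon monoxide | [C-]#[O+] | starting material
15 | 1-(2-hydroxy-3,4,6-trimethoxyphenyl)-3-[3,4,5-tris(benzyloxy)phenyl]prop-2-yn-1-one (not isolated) | COc1cc(OC)c(C(=O)C#Cc2cc(OCc3ccccc3)c(OCc3ccccc3)c(OCc3ccccc3)c2)c(O)c1OC | intermediate
16 | (E)-3-(diethylamino)-1-(2-hydroxy-3,4,6-trimethoxyphenyl)-3-[3,4,5-tris(benzyloxy)phenyl]prop-2-en-1-one (not isolated) | COc1cc(OC)c(C(=O)/C=C(/N(CC)CC)c2cc(OCc3ccccc3)c(OCc3ccccc3)c(OCc3ccccc3)c2)c(O)c1OC | intermediate
17 | 3',4',5'-tris(benzyloxy)-5,7,8-trimethoxyflavone | COc1cc(OC)c2c(=O)cc(-c3cc(OCc4ccccc4)c(OCc4ccccc4)c(OCc4ccccc4)c3)oc2c1OC | intermediate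
18 | 3-lithio-3',4',5'-tris(benzyloxy)-5,7,8-trimethoxyflavone (not isolated) | COc1cc(OC)c2c(=O)c([Li])c(-c3cc(OCc4ccccc4)c(OCc4ccccc4)c(OCc4ccccc4)c3)oc2c1OC | intermediate
19 | dimethyl [3',4',5'-tris(benzyloxy)-5,7,8-trimethoxyflavon-3-yl]boronate (not isolated) | COc1cc(OC)c2c(=O)c(B(OC)OC)c(-c3cc(OCc4ccccc4)c(OCc4ccccc4)c(OCc4ccccc4)c3)oc2c1OC | intermediate
20 | 3',4',5'-tris(benzyloxy)-3-hydroxy-5,7,8-trimethoxyflavone | COc1cc(OC)c2c(=O)c(O)c(-c3cc(OCc4ccccc4)c(OCc4ccccc4)c(OCc4ccccc4)c3)oc2c1OC | intermediate
21 | 3',4',5'-tris(benzyloxy)-3,5,7,8-tetramethoxyflavone | COc1cc(OC)c2c(=O)c(OC)c(-c3cc(OCc4ccccc4)c(OCc4ccccc4)c(OCc4ccccc4)c3)oc2c1OC | intermediate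
22 | 3,7-dimethoxy-2-[3,4,5-tris(benzyloxy)phenyl]-4H-chromene-4,5,8-trione | COC1=CC(=O)C2=C(OC(=C(OC)C2=O)c3cc(OCc4ccccc4)c(OCc4ccccc4)c(OCc4ccccc4)c3)C1=O | intermediate
23 | 3',4',5'-tris(benzyloxy)-5,8-dihydroxy-3,7-dimethoxyflavone (not isolated) | COc1cc(O)c2c(=O)c(OC)c(-c3cc(OCc4ccccc4)c(OCc4ccccc4)c(OCc4ccccc4)c3)oc2c1O | intermediate
24 | 5,8,3',4',5'-pentahydroxy-3,7-dimethoxyflavone | COc1cc(O)c2c(=O)c(OC)c(-c3cc(O)c(O)c(O)c3)oc2c1O | target

## Step count and risks

Total step count: 12. Longest linear sequence: 10 (steps 1–5 and 8–12).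

**Step 8.** Oxidative addition and CO insertion at an iodide flanked by two oxygens may be slow. Direct alkynylation with closure to a benzofuran, capture of the aroyl–palladium species by diethylamine, or alkyne oligomerisation could then outrun ynone formation.
- The fallback brings in C4 as a preformed acyl carbon instead of CO. It sets out from 13 and 9 and returns at 15, and from there to 17.
- Alkyne 13 is deprotonated with n-BuLi (THF, −78 °C) to lithium [3,4,5-tris(benzyloxy)phenyl]acetylide F1.
- F1 is acylated with N-methoxy-N-methylcarbamoyl chloride to the Weinreb amide N-methoxy-N-methyl-3-[3,4,5-tris(benzyloxy)phenyl]prop-2-ynamide F2.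
- Iodophenol 9 is treated with n-BuLi (2.2 equiv, THF, −78 °C) for O-deprotonation and iodine–lithium exchange, giving lithium 2-lithio-3,5,6-trimethoxyphenolate F3.
- F3 adds to F2, and collapse of the chelated adduct on work-up should give ynone 15, now isolated. Warming 15 with Et2NH in EtOH closes it through 16 to 17.

**Step 11.** Electron transfer from the tris(benzyloxy)phenyl ring or the 3-methoxy enol ether may compete with oxidation of ring A. Benzylic oxidation, nitration, or hydrolytic opening of the quinone-fused pyranone are also possible.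
- The fallback replaces outer-sphere oxidation of a tetra-ether by oxidation of a single free phenol. It sets out from 21 and returns at 22.
- AlCl3 in MeCN, chelated between C4=O and the peri 5-oxygen, should remove only the 5-O-methyl group. This gives 3',4',5'-tris(benzyloxy)-5-hydroxy-3,7,8-trimethoxyflavone F4.
- PhI(OAc)2 in MeCN–H2O at 0 °C binds the free phenol of F4 and oxidises the para-methoxyphenol unit to quinone 22.

**Step 9.** Deprotonation may be incomplete, the amide may add at C2 with opening of the pyranone, or the electron-poor vinyl boronate may protodeboronate before oxidation.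
- The fallback oxidises the C2=C3 bond directly. It sets out from 17 and returns at 20.
- Dimethyldioxirane (acetone–CH2Cl2, 0 °C) should give the racemic, necessarily cis-fused 2,3-epoxy-3',4',5'-tris(benzyloxy)-5,7,8-trimethoxyflavanone F5.
- Catalytic p-TsOH opens F5 at C2, where the cation is stabilised by O1 and the aryl group, and loss of H3 gives flavonol 20.

## Further compounds

F1 | step 8 | lithium [3,4,5-tris(benzyloxy)phenyl]acetylide | [Li]C#Cc1cc(OCc2ccccc2)c(OCc2ccccc2)c(OCc2ccccc2)c1
F2 | step 8 | N-methoxy-N-methyl-3-[3,4,5-tris(benzyloxy)phenyl]prop-2-ynamide | CON(C)C(=O)C#Cc1cc(OCc2ccccc2)c(OCc2ccccc2)c(OCc2ccccc2)c1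
F3 | step 8 | lithium 2-lithio-3,5,6-trimethoxyphenolate | COc1cc(OC)c([Li])c(O[Li])c1OC
F4 | step 11 | 3',4',5'-tris(benzyloxy)-5-hydroxy-3,7,8-trimethoxyflavone | COc1cc(O)c2c(=O)c(OC)c(-c3cc(OCc4ccccc4)c(OCc4ccccc4)c(OCc4ccccc4)c3)oc2c1OC
F5 | step 9 | 2,3-epoxy-3',4',5'-tris(benzyloxy)-5,7,8-trimethoxyflavanone (racemic, one enantiomer drawn) | COc1cc(OC)c2C(=O)[C@H]3O[C@@]3(c5cc(OCc4ccccc4)c(OCc4ccccc4)c(OCc4ccccc4)c5)Oc2c1OC
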